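**Retrosynthetic overview**

1. Feature: in the genkwanin half, benzo ring A (C4a–C5–C6–C7–C8–C8a) is fused to pyranone ring C. It carries the 5-hydroxyl and the 7-methoxyl meta to each other. This resorcinol monomethyl ether pattern is what a vinylketene and methoxyacetylene give, with the two oxygens already differentiated.
2. After removal of five MOM groups, ring A is cut at C8–C8a, C5–C6, C7–C8 and C4a–C5. This leads to the monocyclic 2-diazoacetyl-4-pyranone 15, whose C2=C3 bond is the vinyl part, and methoxyacetylene 18.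
3. Diazoketone 15 comes from acid 13. The hindered pyranone C5–luteolin C6 bond (C3–C6'' of the target) comes from a Suzuki–Miyaura coupling of triflate 11 with boronate 5.
4. Triflate 11 comes from comenic acid, whose 5-hydroxyl marks the luteolin site and directs bromine to C6 for ring B. Boronate 5 comes from luteolin by iodination at C6 next to the free 5-hydroxyl.
5. Ring order: the luteolin rings and pyranone ring C are bought, ring B is attached by coupling, and genkwanin ring A is formed last.

Key step: step 13

Assumption: the target SMILES holds no stereocentre and no descriptor for the C3–C6'' axis, so the axis is left uncontrolled and nothing stereochemical has to be set (MOM = methoxymethyl, CH2OCH3).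

**Step 1**
Reactants: 1 luteolin
Product: 2 luteolin 7,3',4'-tris(methoxymethyl) ether (5-hydroxyl free)
Conditions: MOMCl (3.3 equiv), iPr2NEt, DMF, 0 °C to rt
Reagents that add atoms: chloromethyl methyl ether, COCCl
Why: Phenol O-alkylation (MOM protection): the 7-, 3'- and 4'-hydroxyls react as ordinary phenols, whereas the 5-hydroxyl is tied to the C4 carbonyl by a hydrogen bond and should stay free under a mild amine base with a small excess of reagent.

**Step 2**
Reactants: 2 luteolin 7,3',4'-tris(methoxymethyl) ether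
Product: 3 6-iodoluteolin 7,3',4'-tris(methoxymethyl) ether
Conditions: BnMe3N·ICl2 (1.05 equiv), CaCO3, CH2Cl2–MeOH, rt, dark
Reagents that add atoms: benzyltrimethylammonium dichloroiodate, C[N+](C)(C)Cc1ccccc1.Cl[I-]Cl
Why: Electrophilic aromatic iodination with a dichloroiodate salt: in 5-hydroxy-7-alkoxyflavones this reagent type attacks C6, ortho to the free chelated phenol, rather than C8, and CaCO3 takes up the HCl so that the acetals survive.

**Step 3**
Reactants: 3 6-iodoluteolin 7,3',4'-tris(methoxymethyl) ether
Product: 4 6-iodoluteolin 5,7,3',4'-tetrakis(methoxymethyl) ether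
Conditions: NaH, MOMCl, DMF, 0 °C to rt
Reagents that add atoms: chloromethyl methyl ether, COCCl
Why: Williamson-type O-alkylation of the sodium phenoxide: full deprotonation breaks the hydrogen bond to the carbonyl, and the small chloromethyl ether reaches the oxygen between the iodine and the carbonyl.

**Step 4**
Reactants: 4 6-iodoluteolin 5,7,3',4'-tetrakis(methoxymethyl) ether
Product: 5 tetrakis-O-(methoxymethyl)luteolin-6-ylboronic acid pinacol ester
Conditions: pinacolborane, PdCl2(MeCN)2 (3 mol %), SPhos, Et3N, 1,4-dioxane, 80 °C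
Reagents that add atoms: pinacolborane, CC1(C)OBOC1(C)C
Why: Palladium-catalysed borylation of an aryl iodide with pinacolborane (Miyaura-type borylation): the bulky electron-rich biarylphosphine is the ligand of choice for aryl halides with two ortho substituents, and the amine base leaves flavone and acetals untouched.

**Step 5**
Reactants: 6 comenic acid
Product: 7 methyl comenate (methyl 5-hydroxy-4-oxo-4H-pyran-2-carboxylate)
Conditions: MeOH, H2SO4 (cat.), reflux
Reagents that add atoms: methanol, CO
Why: Fischer esterification: the acid is masked as a small ester that survives the couplings and can later be cleaved by mild base, and the enolic 5-hydroxyl is not etherified under these conditions.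

**Step 6**
Reactants: 7 methyl comenate
Product: 8 methyl 6-bromo-5-hydroxy-4-oxo-4H-pyran-2-carboxylate
Conditions: NBS, MeCN, 0 °C to rt
Reagents that add atoms: N-bromosuccinimide, O=C1CCC(=O)N1Br
Why: Electrophilic bromination of an enol: C6 is the β-carbon of the C5 enol and the site at which 3-hydroxy-4-pyranones take up electrophiles, while C3 lies next to the ester-bearing carbon and is deactivated.

**Step 7**
Reactants: 8 methyl 6-bromo-5-hydroxy-4-oxo-4H-pyran-2-carboxylate
Product: 9 methyl 6-bromo-4-oxo-5-(trifluoromethylsulfonyloxy)-4H-pyran-2-carboxylate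
Conditions: Tf2O, pyridine, CH2Cl2, −20 to 0 °C
Reagents that add atoms: trifluoromethanesulfonic anhydride, O=S(=O)(OS(=O)(=O)C(F)(F)F)C(F)(F)F
Why: O-Triflation of the acidic enol turns the oxygen that marks C5 into a coupling handle.

**Step 8**
Reactants: 9 methyl 6-bromo-4-oxo-5-(trifluoromethylsulfonyloxy)-4H-pyran-2-carboxylate; 10 4-(methoxymethoxy)phenylboronic acid
Product: 11 methyl 6-[4-(methoxymethoxy)phenyl]-4-oxo-5-(trifluoromethylsulfonyloxy)-4H-pyran-2-carboxylate
Conditions: Pd(PPh3)4 (5 mol %), K3PO4, 1,4-dioxane, 50 °C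
Reagents that add atoms: none
Why: Site-selective Suzuki–Miyaura coupling: zerovalent palladium with triphenylphosphine inserts into C–Br before C–OTf, and C6 is also the β-carbon of the enone next to the ring oxygen, the position that reacts first in dihalogenated enone heterocycles, so ring B should enter at C6 and the triflate should stay.

**Step 9**
Reactants: 11 methyl 6-[4-(methoxymethoxy)phenyl]-4-oxo-5-(trifluoromethylsulfonyloxy)-4H-pyran-2-carboxylate; 5 tetrakis-O-(methoxymethyl)luteolin-6-ylboronic acid pinacol ester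
Product: 12 methyl 6-[4-(methoxymethoxy)phenyl]-4-oxo-5-[tetrakis-O-(methoxymethyl)luteolin-6-yl]-4H-pyran-2-carboxylate
Conditions: Pd(OAc)2 (10 mol %), SPhos, K3PO4, toluene–H2O (20:1), 90 °C
Reagents that add atoms: none
Why: Suzuki–Miyaura coupling of an electron-poor α-triflyloxy enone, which undergoes fast oxidative addition, with a boronate flanked by two alkoxy groups, a pairing for which SPhos-ligated palladium with K3PO4 is the standard answer; it forms the pyranone C5–luteolin C6 bond, the later C3–C6'' bond.

**Step 10**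
Reactants: 12 methyl 6-[4-(methoxymethoxy)phenyl]-4-oxo-5-[tetrakis-O-(methoxymethyl)luteolin-6-yl]-4H-pyran-2-carboxylate
Product: 13 6-[4-(methoxymethoxy)phenyl]-4-oxo-5-[tetrakis-O-(methoxymethyl)luteolin-6-yl]-4H-pyran-2-carboxylic acid
Conditions: LiOH (1.2 equiv), THF–H2O, 0 °C; then 0.5 M HCl to pH 3, 0 °C
Reagents that add atoms: lithium hydroxide, [Li+].[OH-]
Why: Saponification: the ester sits on the electron-poor pyranone next to the ring oxygen and is activated, so about one equivalent of hydroxide at 0 °C should cleave it faster than it attacks the ring, and the short cold acidification spares the acetals.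

**Step 11**
Reactants: 13 6-[4-(methoxymethoxy)phenyl]-4-oxo-5-[tetrakis-O-(methoxymethyl)luteolin-6-yl]-4H-pyran-2-carboxylic acid
Product: 15 2-diazo-1-{6-[4-(methoxymethoxy)phenyl]-4-oxo-5-[tetrakis-O-(methoxymethyl)luteolin-6-yl]-4H-pyran-2-yl}ethanone, via pyranone-2-carbonyl chloride 14 (not isolated)
Conditions: Me2C=C(Cl)NMe2, CH2Cl2, 0 °C; then CH2N2 (Et2O solution, distilled beforehand from Diazald/KOH, 4 equiv), 0 °C
Reagents that add atoms: diazomethane, C=[N+]=[N-]; 1-chloro-N,N,2-trimethylprop-1-en-1-amine, CC(C)=C(Cl)N(C)C (chlorine of 14 only)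
Why: Acylation of diazomethane by an acid chloride (first stage of the Arndt–Eistert sequence): the chloroenamine makes the chloride without free HCl so the five acetals survive, and acylation at 0 °C should outrun dipolar cycloaddition to the pyranone C2=C3 bond, as it does with chromone-2-carbonyl and other heteroaroyl chlorides.

**Step 12**
Reactants: 16 chloroacetaldehyde dimethyl acetal
Product: 18 methoxyacetylene, via sodium methoxyacetylide 17 (not isolated)
Conditions: NaNH2 (3 equiv), liq. NH3, −33 °C; NH3 evaporated; then H2O (brine), −20 °C; distilled into cold ClCH2CH2Cl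
Reagents that add atoms: sodium amide, [Na+].[NH2-] (sodium of 17 only)
Why: Base-induced double β-elimination (HCl, then methanol) from a chloroacetal, the standard preparation of alkoxyacetylenes, in which the third equivalent of amide holds the volatile product as its sodium salt until the aqueous quench.

**Step 13**
Reactants: 15 2-diazo-1-{6-[4-(methoxymethoxy)phenyl]-4-oxo-5-[tetrakis-O-(methoxymethyl)luteolin-6-yl]-4H-pyran-2-yl}ethanone; 18 methoxyacetylene
Product: 23 target pentakis(methoxymethyl) ether (genkwanin 5-hydroxyl free), via pyranonylketene 19 (not isolated), via 3-methoxy-4-pyranonylcyclobutenone 20 (not isolated), via dienylketene 21 (not isolated), via cyclohexadienone tautomer 22 (not isolated)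
Conditions: 18 (4 equiv), ClCH2CH2Cl, hν (440–450 nm LED), 15 °C, pressure tube; excess 18 vented; then 80 °C
Reagents that add atoms: none
Why: Blue light should reach only the weak n–π* band of the diazoketone, because the flavone and arylpyranone chromophores are expected to be transparent there; nitrogen leaves and the Wolff 1,2-shift moves pyranone C2 (future C8a) from the carbonyl carbon (future C5) to the former diazo carbon (future C8), giving ketene 19 conjugated with the pyranone C2=C3 bond. Ketene 19 and 18 join in a [2+2] cycloaddition (C5–C6 and C7–C8) to cyclobutenone 20, which at 80 °C opens reversibly by four-electron electrocyclic cleavage of the C5–C8 bond to dienylketene 21. Ring A closes by six-electron electrocyclisation of 21, the ketene carbon C5 bonding to pyranone C3 (future C4a), and dienone 22 enolises to the phenol, which is held by a hydrogen bond to the C4 carbonyl. The closest known reaction type is the second-generation (diazoketone) Danheiser benzannulation, established for cycloalkenyl, aryl and heteroaryl diazomethyl ketones with alkoxy- and siloxyacetylenes. The selectivity needed is the orientation of the [2+2] step: the unsubstituted, nucleophilic carbon of the ynol ether attacks the electrophilic ketene carbonyl carbon, which puts the methoxyl on C7 meta to the new 5-hydroxyl, and closure can occur only at C3 because the other neighbour of C2 is the ring oxygen. No stereocentre survives (C4 of 20 and C4a of 22 are transient and racemic), and the reacting C2/C3 edge lies opposite the crowded C5/C6 edge of the pyranone.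

**Step 14**
Reactants: 23 target pentakis(methoxymethyl) ether
Product: 24 CNP0200311.0
Conditions: HCl (conc., cat.), MeOH–THF, 50 °C
Reagents that add atoms: none
Why: Acid-catalysed acetal exchange (MOM cleavage): all five aryl methoxymethyl ethers are transferred to methanol, while the aryl methyl ether at C7 and both flavone cores are inert to dilute acid.

**Compound list**

1 | luteolin | O=c1cc(-c2ccc(O)c(O)c2)oc2cc(O)cc(O)c12 | starting material
2 | luteolin 7,3',4'-tris(methoxymethyl) ether | O=c1cc(-c2ccc(OCOC)c(OCOC)c2)oc2cc(OCOC)cc(O)c12 | intermediate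
3 | 6-iodoluteolin 7,3',4'-tris(methoxymethyl) ether | O=c1cc(-c2ccc(OCOC)c(OCOC)c2)oc2cc(OCOC)c(I)c(O)c12 | intermediate
4 | 6-iodoluteolin 5,7,3',4'-tetrakis(methoxymethyl) ether | O=c1cc(-c2ccc(OCOC)c(OCOC)c2)oc2cc(OCOC)c(I)c(OCOC)c12 | intermediate
5 | tetrakis-O-(methoxymethyl)luteolin-6-ylboronic acid pinacol ester | O=c1cc(-c2ccc(OCOC)c(OCOC)c2)oc2cc(OCOC)c(B3OC(C)(C)C(C)(C)O3)c(OCOC)c12 | intermediate
6 | comenic acid (5-hydroxy-4-oxo-4H-pyran-2-carboxylic acid) | O=C(O)c1cc(=O)c(O)co1 | starting material
7 | methyl comenate | COC(=O)c1cc(=O)c(O)co1 | intermediate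
8 | methyl 6-bromo-5-hydroxy-4-oxo-4H-pyran-2-carboxylate | COC(=O)c1cc(=O)c(O)c(Br)o1 | intermediate
9 | methyl 6-bromo-4-oxo-5-(trifluoromethylsulfonyloxy)-4H-pyran-2-carboxylate | COC(=O)c1cc(=O)c(OS(=O)(=O)C(F)(F)F)c(Br)o1 | intermediate
10 | 4-(methoxymethoxy)phenylboronic acid | COCOc1ccc(B(O)O)cc1 | starting material
11 | methyl 6-[4-(methoxymethoxy)phenyl]-4-oxo-5-(trifluoromethylsulfonyloxy)-4H-pyran-2-carboxylate | COC(=O)c1cc(=O)c(OS(=O)(=O)C(F)(F)F)c(-c2ccc(OCOC)cc2)o1 | intermediate
12 | methyl 6-[4-(methoxymethoxy)phenyl]-4-oxo-5-[tetrakis-O-(methoxymethyl)luteolin-6-yl]-4H-pyran-2-carboxylate | COC(=O)c1cc(=O)c(-c2c(OCOC)cc3oc(-c4ccc(OCOC)c(OCOC)c4)cc(=O)c3c2OCOC)c(-c2ccc(OCOC)cc2)o1 | intermediate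
13 | 6-[4-(methoxymethoxy)phenyl]-4-oxo-5-[tetrakis-O-(methoxymethyl)luteolin-6-yl]-4H-pyran-2-carboxylic acid | O=C(O)c1cc(=O)c(-c2c(OCOC)cc3oc(-c4ccc(OCOC)c(OCOC)c4)cc(=O)c3c2OCOC)c(-c2ccc(OCOC)cc2)o1 | intermediate
14 | acid chloride of 13 | O=C(Cl)c1cc(=O)c(-c2c(OCOC)cc3oc(-c4ccc(OCOC)c(OCOC)c4)cc(=O)c3c2OCOC)c(-c2ccc(OCOC)cc2)o1 | intermediate
15 | 2-diazo-1-{6-[4-(methoxymethoxy)phenyl]-4-oxo-5-[tetrakis-O-(methoxymethyl)luteolin-6-yl]-4H-pyran-2-yl}ethanone | [N-]=[N+]=CC(=O)c1cc(=O)c(-c2c(OCOC)cc3oc(-c4ccc(OCOC)c(OCOC)c4)cc(=O)c3c2OCOC)c(-c2ccc(OCOC)cc2)o1 | intermediate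
16 | chloroacetaldehyde dimethyl acetal (2-chloro-1,1-dimethoxyethane) | COC(CCl)OC | starting material
17 | sodium methoxyacetylide | COC#[C-].[Na+] | intermediate
18 | methoxyacetylene | COC#C | intermediate
19 | (pyranon-2-yl)ketene from the Wolff shift of 15 | O=C=Cc1cc(=O)c(-c2c(OCOC)cc3oc(-c4ccc(OCOC)c(OCOC)c4)cc(=O)c3c2OCOC)c(-c2ccc(OCOC)cc2)o1 | intermediate
20 | 3-methoxy-4-(pyranon-2-yl)cyclobut-2-en-1-one (racemic at C4) | COC1=CC(=O)C1c1cc(=O)c(-c2c(OCOC)cc3oc(-c4ccc(OCOC)c(OCOC)c4)cc(=O)c3c2OCOC)c(-c2ccc(OCOC)cc2)o1 | intermediate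
21 | 3-methoxy-4-(pyranon-2-yl)buta-1,3-dien-1-one (ketene chain and pyranonyl cis on the C=C bond) | O=C=C/C(OC)=C\c1cc(=O)c(-c2c(OCOC)cc3oc(-c4ccc(OCOC)c(OCOC)c4)cc(=O)c3c2OCOC)c(-c2ccc(OCOC)cc2)o1 | intermediate
22 | 4a-H cyclohexadienone tautomer of 23 (racemic at C4a) | COC1=CC(=O)C2C(=C1)OC(c1ccc(OCOC)cc1)=C(c1c(OCOC)cc3oc(-c4ccc(OCOC)c(OCOC)c4)cc(=O)c3c1OCOC)C2=O | intermediate
23 | 5-hydroxy-7-methoxy-2-[4-(methoxymethoxy)phenyl]-3-[tetrakis-O-(methoxymethyl)luteolin-6-yl]-4H-chromen-4-one | COc1cc(O)c2c(=O)c(-c3c(OCOC)cc4oc(-c5ccc(OCOC)c(OCOC)c5)cc(=O)c4c3OCOC)c(-c3ccc(OCOC)cc3)oc2c1 | intermediate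
24 | CNP0200311.0 | COc1cc(O)c2c(=O)c(-c3c(O)cc4oc(-c5ccc(O)c(O)c5)cc(=O)c4c3O)c(-c3ccc(O)cc3)oc2c1 | target

**Step count**

Total step count: 14.
Longest linear sequence: 9 steps, either 5, 6, 7, 8, 9, 10, 11, 13, 14 from comenic acid or 1, 2, 3, 4, 9, 10, 11, 13, 14 from luteolin.

**Steps most likely to fail**

**Step 13.**
- The weak visible absorption of the diazoketone may make nitrogen loss slow.
- Ketene dimerisation, acylation of the product phenol by the ketene, and evaporation or polymerisation of the ynol ether could then overtake the cycloaddition.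
- The large chromophores may also be degraded on long irradiation.

The fallback makes the same ketene without light. It sets out from 15 and comes back at ketene 19, and so at 23. Silver-catalysed Wolff rearrangement of 15 in wet solvent (PhCO2Ag cat., Et3N, THF–H2O, rt, dark) should give the homologous (pyranon-2-yl)acetic acid F1. This acid is kept cold because it is a vinylogous β-keto acid. Me2C=C(Cl)NMe2 in CH2Cl2 at 0 °C should convert it into the (pyranon-2-yl)acetyl chloride F2. Slow addition of Et3N to F2 and excess 18 at 0 °C dehydrochlorinates the acidic methylene to 19. Ketene 19 is trapped as 20, and 20 is then heated at 80 °C as in the main route.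

**Step 9.**
- Transmetalation of the boronate between two ortho MOM ethers may be slow.
- Protodeboronation of 5 and base hydrolysis of the triflate and ester functions of 11 could then consume both partners.

The fallback is a base-free Negishi coupling. It sets out from iodide 4 and comes back at 12. Direct insertion of zinc dust in the presence of LiCl (THF, 50 °C), which tolerates the flavone carbonyl, should give the luteolin-6-ylzinc iodide F3. This is coupled with triflate 11 under Pd2(dba)3/RuPhos in THF at 60 °C.

**Step 8.**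
- Site selectivity may be lost, through insertion into the C5–OTf bond or double coupling.
- The base may attack C6 of the very electron-poor bromotriflate by addition–elimination, which would erode the coupling.

The fallback separates the two tasks. It sets out from 8 and comes back at 11.
- Benzylation of 8 (BnBr, K2CO3, DMF) should give methyl 5-(benzyloxy)-6-bromo-4-oxo-4H-pyran-2-carboxylate F4.
- Suzuki–Miyaura coupling of its only halide with 10 (Pd(PPh3)4, K3PO4, dioxane) should give methyl 5-(benzyloxy)-6-[4-(methoxymethoxy)phenyl]-4-oxo-4H-pyran-2-carboxylate F5.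
- Hydrogenolysis (H2, Pd/C, EtOAc) should free methyl 5-hydroxy-6-[4-(methoxymethoxy)phenyl]-4-oxo-4H-pyran-2-carboxylate F6.
- Triflation of F6 (Tf2O, pyridine) gives 11.

**Further compounds**

F1 | step 13 | {6-[4-(methoxymethoxy)phenyl]-4-oxo-5-[tetrakis-O-(methoxymethyl)luteolin-6-yl]-4H-pyran-2-yl}acetic acid | O=C(O)Cc1cc(=O)c(-c2c(OCOC)cc3oc(-c4ccc(OCOC)c(OCOC)c4)cc(=O)c3c2OCOC)c(-c2ccc(OCOC)cc2)o1
F2 | step 13 | acid chloride of F1 | O=C(Cl)Cc1cc(=O)c(-c2c(OCOC)cc3oc(-c4ccc(OCOC)c(OCOC)c4)cc(=O)c3c2OCOC)c(-c2ccc(OCOC)cc2)o1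
F3 | step 9 | tetrakis-O-(methoxymethyl)luteolin-6-ylzinc iodide | I[Zn]c1c(OCOC)cc2oc(-c3ccc(OCOC)c(OCOC)c3)cc(=O)c2c1OCOC
F4 | step 8 | methyl 5-(benzyloxy)-6-bromo-4-oxo-4H-pyran-2-carboxylate | COC(=O)c1cc(=O)c(OCc2ccccc2)c(Br)o1
F5 | step 8 | methyl 5-(benzyloxy)-6-[4-(methoxymethoxy)phenyl]-4-oxo-4H-pyran-2-carboxylate | COC(=O)c1cc(=O)c(OCc2ccccc2)c(-c2ccc(OCOC)cc2)o1
F6 | step 8 | methyl 5-hydroxy-6-[4-(methoxymethoxy)phenyl]-4-oxo-4H-pyran-2-carboxylate | COC(=O)c1cc(=O)c(O)c(-c2ccc(OCOC)cc2)o1
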